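**Strategy.** The α-methylene-γ-butyrolactone (O–C12(=O)–C11(=C13)–C7–C6, germacranolide numbering) is cut so that its O–C12=O unit is carbon dioxide. A terminal alkyne (C11≡C13) on C7 and an inverted tosylate on C6 serve as the latent lactone. In the key step zerovalent nickel joins the alkyne and CO2 at C11, and the acrylate oxygen thus made displaces the C6 tosylate with inversion, closing the trans-fused lactone in one operation. The precursor is an open-chain alkynyl epoxy tosylate, assembled by indium-mediated propargylation of an epoxy aldehyde with an L-threonate-derived mesylate; the ten-membered ring is closed afterwards by metathesis between a vinyl epoxide and the C10 acrylate.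

Key step: step 20

Remark (assumption): germacranolide numbering is used throughout (ring C1–C10, lactone carbons C11–C13, ester carbon C14, methyl C15); TBS = tert-butyldimethylsilyl, TES = triethylsilyl; compounds 1, 11 and 17 are taken as commercial.

**East fragment (C7–C10, C14)**

Step 1
Reactants: 1 methyl 3,4-O-isopropylidene-L-threonate
Product: 2 methyl (2R)-2-[(tert-butyldimethylsilyl)oxy]-2-[(4S)-2,2-dimethyl-1,3-dioxolan-4-yl]acetate
Conditions: TBSCl, imidazole, DMF, 23 °C
Reagents that add atoms: tert-butyldimethylsilyl chloride, CC(C)(C)[Si](C)(C)Cl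
Why: Silyl ether formation caps the only free hydroxyl, the future C9 oxygen, so that the ester can be reduced, and no stereocentre is affected.

Step 2
Reactants: 2 methyl (2R)-2-[(tert-butyldimethylsilyl)oxy]-2-[(4S)-2,2-dimethyl-1,3-dioxolan-4-yl]acetate
Product: 3 (2R)-2-[(tert-butyldimethylsilyl)oxy]-2-[(4S)-2,2-dimethyl-1,3-dioxolan-4-yl]acetaldehyde
Conditions: i-Bu2AlH (1.1 equiv), CH2Cl2, −78 °C
Reagents that add atoms: none
Why: Partial DIBAL reduction stops at the aldehyde because the aluminium hemiacetal of an α-silyloxy ester is stable at −78 °C until work-up, and these non-basic conditions should not epimerize C9.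

Step 3
Reactants: 3 (2R)-2-[(tert-butyldimethylsilyl)oxy]-2-[(4S)-2,2-dimethyl-1,3-dioxolan-4-yl]acetaldehyde
Product: 4 (4S)-4-[(1S)-1-[(tert-butyldimethylsilyl)oxy]prop-2-yn-1-yl]-2,2-dimethyl-1,3-dioxolane
Conditions: dimethyl (1-diazo-2-oxopropyl)phosphonate, K2CO3, MeOH, 0 → 23 °C
Reagents that add atoms: dimethyl (1-diazo-2-oxopropyl)phosphonate, COP(=O)(OC)C(=[N+]=[N-])C(C)=O
Why: The Ohira–Bestmann variant of the Seyferth–Gilbert homologation converts the aldehyde into the terminal alkyne (C10≡CH) under carbonate conditions mild enough to keep the α-silyloxy centre intact.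

Step 4
Reactants: 4 (4S)-4-[(1S)-1-[(tert-butyldimethylsilyl)oxy]prop-2-yn-1-yl]-2,2-dimethyl-1,3-dioxolane
Product: 5 methyl 2-[(S)-[(tert-butyldimethylsilyl)oxy][(4S)-2,2-dimethyl-1,3-dioxolan-4-yl]methyl]prop-2-enoate
Conditions: Pd(OAc)2 (2 mol %), 2-(diphenylphosphino)pyridine, MsOH (cat.), CO (5 bar), MeOH (10 equiv), CH2Cl2, 25 °C
Reagents that add atoms: carbon monoxide, [C-]#[O+]; methanol, CO
Why: Palladium-catalysed hydromethoxycarbonylation with the pyridylphosphine ligand adds H and CO2Me across a terminal alkyne in the Markovnikov sense, giving the 2-substituted acrylate that carries C14 and the methylene later lost in ring closure.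

Step 5
Reactants: 5 methyl 2-[(S)-[(tert-butyldimethylsilyl)oxy][(4S)-2,2-dimethyl-1,3-dioxolan-4-yl]methyl]prop-2-enoate
Product: 6 methyl 2-[(1S,2S)-1-[(tert-butyldimethylsilyl)oxy]-2,3-dihydroxypropyl]prop-2-enoate
Conditions: AcOH/H2O (4:1), 40 °C
Reagents that add atoms: none
Why: Mild acid hydrolysis (acetal cleavage) removes the terminal acetonide while the secondary TBS ether survives, exposing the C7/C8 diol.

Step 6
Reactants: 6 methyl 2-[(1S,2S)-1-[(tert-butyldimethylsilyl)oxy]-2,3-dihydroxypropyl]prop-2-enoate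
Product: 7 methyl 2-[(1S,2S)-1-[(tert-butyldimethylsilyl)oxy]-2,3-bis[(triethylsilyl)oxy]propyl]prop-2-enoate
Conditions: TESCl (2.5 equiv), imidazole, DMAP (cat.), CH2Cl2, 0 °C
Reagents that add atoms: triethylsilyl chloride, CC[Si](Cl)(CC)CC
Why: Bis-silylation (silyl ether formation) gives one primary and one secondary TES ether that the next step can tell apart.

Step 7
Reactants: 7 methyl 2-[(1S,2S)-1-[(tert-butyldimethylsilyl)oxy]-2,3-bis[(triethylsilyl)oxy]propyl]prop-2-enoate
Product: 8 methyl 2-[(1S,2R)-1-[(tert-butyldimethylsilyl)oxy]-3-oxo-2-[(triethylsilyl)oxy]propyl]prop-2-enoate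
Conditions: (COCl)2, DMSO, CH2Cl2, −78 → −30 °C; Et3N, −78 → 0 °C
Reagents that add atoms: none
Why: Under Swern conditions a primary triethylsilyl ether is cleaved and oxidized directly to the aldehyde (oxidative desilylation) while secondary TES and TBS ethers stay, so C7 becomes the aldehyde in one step.

Step 8
Reactants: 8 methyl 2-[(1S,2R)-1-[(tert-butyldimethylsilyl)oxy]-3-oxo-2-[(triethylsilyl)oxy]propyl]prop-2-enoate
Product: 9 methyl 2-[(1S,2S,3S)-1-[(tert-butyldimethylsilyl)oxy]-3-hydroxy-2-[(triethylsilyl)oxy]pent-4-yn-1-yl]prop-2-enoate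
Conditions: HC≡CMgBr, THF, −78 °C
Reagents that add atoms: ethynylmagnesium bromide, C#C[Mg]Br
Why: Felkin–Anh addition of the alkynyl Grignard reagent to the α-silyloxy aldehyde should give mainly the 7,8-anti propargylic alcohol (C7 set by substrate control), and at −78 °C the aldehyde reacts well before the hindered acrylate ester.

Step 9
Reactants: 9 methyl 2-[(1S,2S,3S)-1-[(tert-butyldimethylsilyl)oxy]-3-hydroxy-2-[(triethylsilyl)oxy]pent-4-yn-1-yl]prop-2-enoate
Product: 10 methyl 2-[(1S,2R,3S)-1-[(tert-butyldimethylsilyl)oxy]-3-[(methylsulfonyl)oxy]-2-[(triethylsilyl)oxy]pent-4-yn-1-yl]prop-2-enoate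
Conditions: MsCl, Et3N, CH2Cl2, −40 °C
Reagents that add atoms: methanesulfonyl chloride, CS(=O)(=O)Cl
Why: Mesylation (sulfonate ester formation) with retention turns the C7 hydroxyl into the leaving group needed for anti SN2′ oxidative addition in the coupling.

**West fragment (C3–C6, C15)**

Step 10
Reactants: 11 3-methylbut-2-en-1-yl acetate (prenyl acetate)
Product: 12 (2E)-4-hydroxy-3-methylbut-2-en-1-yl acetate
Conditions: SeO2 (0.5 equiv), t-BuOOH, CH2Cl2, 23 °C
Reagents that add atoms: tert-butyl hydroperoxide, CC(C)(C)OO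
Why: Riley allylic oxidation (ene reaction then [2,3]-shift) hydroxylates the E-methyl group of the trisubstituted alkene selectively, giving the E-allylic alcohol with C3 and C6 trans across C4=C5.

Step 11
Reactants: 12 (2E)-4-hydroxy-3-methylbut-2-en-1-yl acetate
Product: 13 [(2R,3R)-3-(hydroxymethyl)-3-methyloxiran-2-yl]methyl acetate
Conditions: Ti(Oi-Pr)4, D-(−)-diethyl tartrate, t-BuOOH, 4 Å MS, CH2Cl2, −20 °C
Reagents that add atoms: tert-butyl hydroperoxide, CC(C)(C)OO
Why: Sharpless asymmetric epoxidation with the D-(−)-tartrate delivers oxygen to the alkene face that sets C4 and C5 as in the target (reagent control on a 2-methyl-substituted E-allylic alcohol).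

Step 12
Reactants: 13 [(2R,3R)-3-(hydroxymethyl)-3-methyloxiran-2-yl]methyl acetate
Product: 14 [(2R,3R)-3-methyl-3-{[(triethylsilyl)oxy]methyl}oxiran-2-yl]methyl acetate
Conditions: TESCl, imidazole, CH2Cl2, 0 °C
Reagents that add atoms: triethylsilyl chloride, CC[Si](Cl)(CC)CC
Why: Silyl ether formation protects the C3 hydroxyl as a primary TES ether that can later be oxidized directly.

Step 13
Reactants: 14 [(2R,3R)-3-methyl-3-{[(triethylsilyl)oxy]methyl}oxiran-2-yl]methyl acetate
Product: 15 [(2R,3R)-3-methyl-3-{[(triethylsilyl)oxy]methyl}oxiran-2-yl]methanol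
Conditions: K2CO3, MeOH, 0 °C
Reagents that add atoms: none
Why: Base-catalysed transesterification (methanolysis) removes the acetate at 0 °C, where Payne rearrangement of the hindered trisubstituted epoxide should not compete.

Step 14
Reactants: 15 [(2R,3R)-3-methyl-3-{[(triethylsilyl)oxy]methyl}oxiran-2-yl]methanol
Product: 16 (2S,3R)-3-methyl-3-{[(triethylsilyl)oxy]methyl}oxirane-2-carbaldehyde
Conditions: Dess–Martin periodinane, NaHCO3, CH2Cl2, 0 → 23 °C
Reagents that add atoms: none
Why: Buffered Dess–Martin oxidation gives the epoxy aldehyde (C6) without opening the epoxide or epimerizing C5.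

**Side-chain acid**

Step 15
Reactants: 17 (2Z)-2-methylbut-2-enoic acid (angelic acid)
Product: 18 (2Z)-2-methylbut-2-en-1-ol
Conditions: LiAlH4, Et2O, 0 °C
Reagents that add atoms: none
Why: Hydride reduction of the acid gives the allylic alcohol with the Z geometry retained.

Step 16
Reactants: 18 (2Z)-2-methylbut-2-en-1-ol
Product: 19 [(2R,3S)-2,3-dimethyloxiran-2-yl]methanol
Conditions: Ti(Oi-Pr)4, D-(−)-diethyl tartrate, t-BuOOH, 4 Å MS, CH2Cl2, −20 °C
Reagents that add atoms: tert-butyl hydroperoxide, CC(C)(C)OO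
Why: Sharpless asymmetric epoxidation with the D-(−)-tartrate sets both epoxide carbons by reagent control.

Step 17
Reactants: 19 [(2R,3S)-2,3-dimethyloxiran-2-yl]methanol
Product: 20 (2S,3S)-2,3-dimethyloxirane-2-carboxylic acid
Conditions: RuCl3 (cat.), NaIO4, MeCN/CCl4/H2O, 0 → 23 °C
Reagents that add atoms: sodium periodate, [Na+].[O-]I(=O)(=O)=O; water, O
Why: Ruthenium tetroxide oxidation takes the primary alcohol to the acid without touching the epoxide stereocentres.

**Union, key step and end game**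

Step 18
Reactants: 10 methyl 2-[(1S,2R,3S)-1-[(tert-butyldimethylsilyl)oxy]-3-[(methylsulfonyl)oxy]-2-[(triethylsilyl)oxy]pent-4-yn-1-yl]prop-2-enoate; 16 (2S,3R)-3-methyl-3-{[(triethylsilyl)oxy]methyl}oxirane-2-carbaldehyde
Product: 21 open-chain homopropargylic alcohol (3-OTES, 4,5-epoxide, 6-OH with the C6 configuration of the target, 7-ethynyl, 8-OTES, 9-OTBS, C10(=CH2)CO2Me)
Conditions: Pd(dppf)Cl2 (5 mol %), InI (1.5 equiv), THF/HMPA (3:1), 23 °C
Reagents that add atoms: none
Why: In this Marshall-type propargylation zerovalent palladium formed in situ adds anti SN2′ to the mesylate, the allenylpalladium is transmetalated to an allenylindium, and this adds to the aldehyde through a closed six-membered transition state, so that C7 is set by chirality transfer (net inversion) and the C6 hydroxyl anti to C8, while the minor C6 epimer favoured by the Felkin–Anh bias of the aldehyde would give the same tosylate 22 by direct tosylation.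

Step 19
Reactants: 21 open-chain homopropargylic alcohol (6-OH with the C6 configuration of the target)
Product: 22 open-chain 6-epi tosylate (as 21 but C6–OTs with inverted C6)
Conditions: PPh3, DIAD, Zn(OTs)2, toluene, 23 °C
Reagents that add atoms: zinc bis(4-methylbenzenesulfonate), [Zn+2].Cc1ccc(cc1)S(=O)(=O)[O-].Cc1ccc(cc1)S(=O)(=O)[O-]
Why: Mitsunobu substitution with tosylate as the nucleophile replaces the activated C6 oxygen with inversion, giving the 6-epi tosylate that the lactonization will invert back.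

Step 20
Reactants: 22 open-chain 6-epi tosylate
Product: 25 α-methylene-γ-butyrolactone bearing the 4,5-epoxide side chain on C6 and the C8–C10 side chain on C7, via nickelalactone 23 (not isolated), via tosyloxy acrylic acid 24 (not isolated)
Conditions: Ni(cod)2 (1.2 equiv), DBU (3 equiv), CO2 (1 atm), THF, 0 °C; then AcOH (2.4 equiv), 0 °C; then Cs2CO3, DMF, 45 °C
Reagents that add atoms: carbon dioxide, O=C=O
Why: Zerovalent nickel ligated by DBU binds the only alkyne and couples it oxidatively with CO2 to an oxanickelacyclopentenone in which the CO2 carbon is bonded to the internal carbon C11 and nickel to the terminal C13, the Markovnikov sense expected for terminal alkynes under these conditions; acetic acid then cleaves the C13–Ni and O–Ni bonds and the caesium salt of the resulting 2-substituted acrylic acid attacks C6 from the face opposite to the tosylate. The closest known reaction types are the nickel-mediated hydrocarboxylation of alkynes with CO2 and the lactonization of a γ-sulfonyloxy carboxylate. One ring is closed, the γ-lactone, by 5-exo-tet displacement, and C11=C13 emerges as its exocyclic methylene. The only stereocentre changed is C6, where inversion of the 6-epi tosylate gives the oxygen trans to the C7 substituent as in the target, while C7 and the epoxide are untouched. The step needs selectivity for the alkyne over the acrylate and the epoxide, which the stoichiometric nickel consumed by the faster alkyne–CO2 coupling at 0 °C should secure, and substitution over elimination or epoxide opening, which the five-membered ring closure at the better leaving group should secure.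

Step 21
Reactants: 25 α-methylene-γ-butyrolactone with C3–OTES, 8-OTES, 9-OTBS
Product: 26 lactone C3 aldehyde (as 25 but C3 = CHO)
Conditions: (COCl)2, DMSO, CH2Cl2, −78 → −30 °C; Et3N, −78 → 0 °C
Reagents that add atoms: none
Why: The same Swern oxidative desilylation converts only the primary C3 TES ether into the aldehyde, which has no α-hydrogen and therefore cannot epimerize.

Step 22
Reactants: 26 lactone C3 aldehyde
Product: 28 lactone vinyl diepoxide (cis-2,3-epoxide carrying a vinyl group on C2; trans-4,5-epoxide), via syn-chlorohydrin 27 (not isolated)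
Conditions: allyl chloride, LiN(c-C6H11)2, (+)-Ipc2BOMe, BF3·OEt2, Et2O, −95 °C; then 26, −95 °C; MeOH; then DBU, CH2Cl2, 0 → 23 °C
Reagents that add atoms: allyl chloride, C=CCCl
Why: Brown-type (Z)-γ-chloroallylboration through a chair transition state gives the syn chlorohydrin by reagent-controlled attack on the Re face of the aldehyde, reinforced by its Felkin–Anh bias, which sets C3 and C2, and DBU then closes the cis-2,3-epoxide by intramolecular Williamson displacement with inversion at C2.

Step 23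
Reactants: 28 lactone vinyl diepoxide
Product: 29 ten-membered macrocycle (target skeleton with 8-OTES and 9-OTBS)
Conditions: [RuCl2(H2IMes)(=CH-C6H4-2-Oi-Pr)] (second-generation Hoveyda–Grubbs catalyst, 15 mol %), toluene (1 mM), 80 °C
Reagents that add atoms: none
Why: Ring-closing metathesis starts at the monosubstituted vinyl epoxide and closes onto the 2-substituted acrylate, the ten-membered ring allowing only the ring-cis C1=C10 geometry (C14 trans to C2), while closure onto the lactone methylene would need an eight-membered ring spanning the trans-epoxide.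

Step 24
Reactants: 29 ten-membered macrocycle (8-OTES, 9-OTBS)
Product: 30 macrocyclic C8 alcohol (8-OH, 9-OTBS)
Conditions: HF·pyridine, pyridine, THF, 0 °C
Reagents that add atoms: none
Why: Buffered HF·pyridine cleaves the secondary TES ether much faster than the TBS ether (selective desilylation), freeing only the C8 hydroxyl.

Step 25
Reactants: 30 macrocyclic C8 alcohol; 20 (2S,3S)-2,3-dimethyloxirane-2-carboxylic acid
Product: 31 macrocyclic C8 epoxyangelate (9-OTBS)
Conditions: 2,4,6-trichlorobenzoyl chloride, Et3N, THF, 23 °C; then 30, DMAP, toluene, 23 °C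
Reagents that add atoms: none
Why: Yamaguchi esterification through the mixed anhydride acylates the hindered C8 alcohol with retention at all centres, the α-quaternary epoxy acid having no epimerizable position.

Step 26
Reactants: 31 macrocyclic C8 epoxyangelate (9-OTBS)
Product: 32 macrocyclic C9 alcohol (8-epoxyangelate, 9-OH)
Conditions: HF·pyridine, THF, 23 °C
Reagents that add atoms: none
Why: Fluoride-mediated desilylation removes the TBS ether under non-basic conditions in which the hindered C8 ester should not migrate.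

Step 27
Reactants: 32 macrocyclic C9 alcohol
Product: 33 CNP0077535.2
Conditions: Ac2O, pyridine, DMAP (cat.), CH2Cl2, 0 °C
Reagents that add atoms: acetic anhydride, CC(=O)OC(C)=O
Why: DMAP-catalysed acetylation of the C9 allylic alcohol completes the target without touching the epoxides or the conjugated lactone.

**Compound list**

1 | methyl 3,4-O-isopropylidene-L-threonate, i.e. methyl (2R)-2-[(4S)-2,2-dimethyl-1,3-dioxolan-4-yl]-2-hydroxyacetate | COC(=O)[C@H](O)[C@@H]1COC(C)(C)O1 | starting material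
2 | methyl (2R)-2-[(tert-butyldimethylsilyl)oxy]-2-[(4S)-2,2-dimethyl-1,3-dioxolan-4-yl]acetate | COC(=O)[C@H](O[Si](C)(C)C(C)(C)C)[C@@H]1COC(C)(C)O1 | intermediate
3 | (2R)-2-[(tert-butyldimethylsilyl)oxy]-2-[(4S)-2,2-dimethyl-1,3-dioxolan-4-yl]acetaldehyde | O=C[C@H](O[Si](C)(C)C(C)(C)C)[C@@H]1COC(C)(C)O1 | intermediate
4 | (4S)-4-[(1S)-1-[(tert-butyldimethylsilyl)oxy]prop-2-yn-1-yl]-2,2-dimethyl-1,3-dioxolane | C#C[C@H](O[Si](C)(C)C(C)(C)C)[C@@H]1COC(C)(C)O1 | intermediate
5 | methyl 2-[(S)-[(tert-butyldimethylsilyl)oxy][(4S)-2,2-dimethyl-1,3-dioxolan-4-yl]methyl]prop-2-enoate | C=C(C(=O)OC)[C@H](O[Si](C)(C)C(C)(C)C)[C@@H]1COC(C)(C)O1 | intermediate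
6 | methyl 2-[(1S,2S)-1-[(tert-butyldimethylsilyl)oxy]-2,3-dihydroxypropyl]prop-2-enoate | C=C(C(=O)OC)[C@H](O[Si](C)(C)C(C)(C)C)[C@@H](O)CO | intermediate
7 | methyl 2-[(1S,2S)-1-[(tert-butyldimethylsilyl)oxy]-2,3-bis[(triethylsilyl)oxy]propyl]prop-2-enoate | C=C(C(=O)OC)[C@H](O[Si](C)(C)C(C)(C)C)[C@@H](O[Si](CC)(CC)CC)CO[Si](CC)(CC)CC | intermediate
8 | methyl 2-[(1S,2R)-1-[(tert-butyldimethylsilyl)oxy]-3-oxo-2-[(triethylsilyl)oxy]propyl]prop-2-enoate | C=C(C(=O)OC)[C@H](O[Si](C)(C)C(C)(C)C)[C@@H](O[Si](CC)(CC)CC)C=O | intermediate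
9 | methyl 2-[(1S,2S,3S)-1-[(tert-butyldimethylsilyl)oxy]-3-hydroxy-2-[(triethylsilyl)oxy]pent-4-yn-1-yl]prop-2-enoate | C#C[C@H](O)[C@H](O[Si](CC)(CC)CC)[C@@H](O[Si](C)(C)C(C)(C)C)C(=C)C(=O)OC | intermediate
10 | methyl 2-[(1S,2R,3S)-1-[(tert-butyldimethylsilyl)oxy]-3-[(methylsulfonyl)oxy]-2-[(triethylsilyl)oxy]pent-4-yn-1-yl]prop-2-enoate | C#C[C@H](OS(C)(=O)=O)[C@H](O[Si](CC)(CC)CC)[C@@H](O[Si](C)(C)C(C)(C)C)C(=C)C(=O)OC | intermediate
11 | 3-methylbut-2-en-1-yl acetate (prenyl acetate) | CC(C)=CCOC(C)=O | starting material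
12 | (2E)-4-hydroxy-3-methylbut-2-en-1-yl acetate | CC(=O)OC/C=C(\C)CO | intermediate
13 | [(2R,3R)-3-(hydroxymethyl)-3-methyloxiran-2-yl]methyl acetate | CC(=O)OC[C@H]1O[C@]1(C)CO | intermediate
14 | [(2R,3R)-3-methyl-3-{[(triethylsilyl)oxy]methyl}oxiran-2-yl]methyl acetate | CC(=O)OC[C@H]1O[C@]1(C)CO[Si](CC)(CC)CC | intermediate
15 | [(2R,3R)-3-methyl-3-{[(triethylsilyl)oxy]methyl}oxiran-2-yl]methanol | OC[C@H]1O[C@]1(C)CO[Si](CC)(CC)CC | intermediate
16 | (2S,3R)-3-methyl-3-{[(triethylsilyl)oxy]methyl}oxirane-2-carbaldehyde | O=C[C@H]1O[C@]1(C)CO[Si](CC)(CC)CC | intermediate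
17 | (2Z)-2-methylbut-2-enoic acid (angelic acid) | C/C=C(/C)C(=O)O | starting material
18 | (2Z)-2-methylbut-2-en-1-ol | C/C=C(/C)CO | intermediate
19 | [(2R,3S)-2,3-dimethyloxiran-2-yl]methanol | OC[C@@]1(C)O[C@H]1C | intermediate
20 | (2S,3S)-2,3-dimethyloxirane-2-carboxylic acid | O=C(O)[C@@]1(C)O[C@H]1C | intermediate
21 | open-chain homopropargylic alcohol: 3-OTES, trans-4,5-epoxide (C4 methyl), 6-OH with the C6 configuration of the target, 7-ethynyl, 8-OTES, 9-OTBS, C10(=CH2)CO2Me | C#C[C@@H]([C@H](O)[C@H]1O[C@]1(C)CO[Si](CC)(CC)CC)[C@H](O[Si](CC)(CC)CC)[C@@H](O[Si](C)(C)C(C)(C)C)C(=C)C(=O)OC | intermediate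
22 | open-chain 6-epi tosylate: as 21 but C6–OTs with inverted C6 | C#C[C@@H]([C@@H](OS(=O)(=O)c1ccc(C)cc1)[C@H]1O[C@]1(C)CO[Si](CC)(CC)CC)[C@H](O[Si](CC)(CC)CC)[C@@H](O[Si](C)(C)C(C)(C)C)C(=C)C(=O)OC | intermediate
23 | nickelalactone: oxanickelacyclopentenone from C11≡C13 and CO2 (Ni on C13, C12 on C11; DBU ligands on nickel not drawn) | O=C1O[Ni]C=C1[C@@H]([C@@H](OS(=O)(=O)c2ccc(C)cc2)[C@H]2O[C@]2(C)CO[Si](CC)(CC)CC)[C@H](O[Si](CC)(CC)CC)[C@@H](O[Si](C)(C)C(C)(C)C)C(=C)C(=O)OC | intermediate
24 | tosyloxy acrylic acid: 2-substituted acrylic acid (C12 acid on C11, C11=C13H2), C6–OTs retained; reacts on as its caesium salt | C=C(C(=O)O)[C@@H]([C@@H](OS(=O)(=O)c1ccc(C)cc1)[C@H]1O[C@]1(C)CO[Si](CC)(CC)CC)[C@H](O[Si](CC)(CC)CC)[C@@H](O[Si](C)(C)C(C)(C)C)C(=C)C(=O)OC | intermediate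
25 | α-methylene-γ-butyrolactone: trans-6,7-lactone, C6 carries the 4,5-epoxide with C3–OTES, C7 carries C8(OTES)–C9(OTBS)–C10(=CH2)CO2Me | C=C1C(=O)O[C@H]([C@H]2O[C@]2(C)CO[Si](CC)(CC)CC)[C@H]1[C@H](O[Si](CC)(CC)CC)[C@@H](O[Si](C)(C)C(C)(C)C)C(=C)C(=O)OC | intermediate
26 | lactone C3 aldehyde: as 25 but C3 = CHO | C=C1C(=O)O[C@H]([C@H]2O[C@]2(C)C=O)[C@H]1[C@H](O[Si](CC)(CC)CC)[C@@H](O[Si](C)(C)C(C)(C)C)C(=C)C(=O)OC | intermediate
27 | syn-chlorohydrin: 3-OH, 2-Cl, C1 vinyl; otherwise as 26 | C=C[C@H](Cl)[C@@H](O)[C@@]2(C)O[C@@H]2[C@H]1OC(=O)C(=C)[C@@H]1[C@H](O[Si](CC)(CC)CC)[C@@H](O[Si](C)(C)C(C)(C)C)C(=C)C(=O)OC | intermediate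
28 | lactone vinyl diepoxide: cis-2,3-epoxide with vinyl on C2, trans-4,5-epoxide, 8-OTES, 9-OTBS, C10(=CH2)CO2Me | C=C[C@H]1O[C@H]1[C@@]2(C)O[C@@H]2[C@H]3OC(=O)C(=C)[C@@H]3[C@H](O[Si](CC)(CC)CC)[C@@H](O[Si](C)(C)C(C)(C)C)C(=C)C(=O)OC | intermediate
29 | ten-membered macrocycle: target skeleton with 8-OTES and 9-OTBS | C=C1C(=O)O[C@H]2[C@H]1[C@H](O[Si](CC)(CC)CC)[C@@H](O[Si](C)(C)C(C)(C)C)/C(C(=O)OC)=C\[C@H]1O[C@H]1[C@@]1(C)O[C@H]21 | intermediate
30 | macrocyclic C8 alcohol: 8-OH, 9-OTBS | C=C1C(=O)O[C@H]2[C@H]1[C@H](O)[C@@H](O[Si](C)(C)C(C)(C)C)/C(C(=O)OC)=C\[C@H]1O[C@H]1[C@@]1(C)O[C@H]21 | intermediate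
31 | macrocyclic C8 (2S,3S)-epoxyangelate, 9-OTBS | C=C1C(=O)O[C@H]2[C@H]1[C@H](OC(=O)[C@@]1(C)O[C@H]1C)[C@@H](O[Si](C)(C)C(C)(C)C)/C(C(=O)OC)=C\[C@H]1O[C@H]1[C@@]1(C)O[C@H]21 | intermediate
32 | macrocyclic C9 alcohol: 8-epoxyangelate, 9-OH | C=C1C(=O)O[C@H]2[C@H]1[C@H](OC(=O)[C@@]1(C)O[C@H]1C)[C@@H](O)/C(C(=O)OC)=C\[C@H]1O[C@H]1[C@@]1(C)O[C@H]21 | intermediate
33 | CNP0077535.2 (2R,3R,4S,5R,6S,7R,8S,9S; ester 2S,3S; C1=C10 with C14 trans to C2) | C=C1C(=O)O[C@H]2[C@H]1[C@H](OC(=O)[C@@]1(C)O[C@H]1C)[C@@H](OC(C)=O)/C(C(=O)OC)=C\[C@H]1O[C@H]1[C@@]1(C)O[C@H]21 | target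

**Step count.** 27 steps in total; the longest linear sequence is 19 steps (steps 1–9, then 18–27).

**Steps most likely to fail**

Step 20 (key step). The carbon dioxide may add at the terminal alkyne carbon, nickel may be diverted by the acrylate, or the caesium carboxylate may eliminate the tosylate instead of displacing it. Fallback: setting out from 22, copper-catalysed Markovnikov protoboration of the alkyne ([(SIMes)CuCl], NaOt-Bu, B2pin2, MeOH, THF) would give the 1,1-disubstituted alkenyl pinacolboronate F1. Copper-catalysed carboxylation of its C–B bond under CO2 ([(IPr)CuCl], CsF, DMF, 90 °C) would form the caesium salt of 24, which lactonizes in the same pot, so the route is rejoined at 25.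

Step 23. The ruthenium carbene formed at the vinyl epoxide may fail to engage the hindered acrylate beside the silyl ether, so that dimerization replaces ring closure. Fallback: the ring closure is moved behind the two acylation-related steps and run on a hydroxyl-assisted substrate. Setting out from 28, HF·pyridine/pyridine would give the diene C8 alcohol F2, Yamaguchi esterification with 20 the diene C8 epoxyangelate F3, and HF·pyridine the diene C9 allylic alcohol F4. Metathesis of F4, where the free hydroxyl next to the 1,1-disubstituted alkene assists loading of ruthenium and the silyl group no longer shields it, would give 32, where the route is rejoined.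

Step 19. Mitsunobu activation of the hindered epoxy carbinol may stall or end in elimination rather than clean inversion. Fallback: setting out from 21, Dess–Martin oxidation would give the epoxy ketone F5. Chelation-controlled reduction with Zn(BH4)2 (Et2O, −20 °C) should give the erythro epoxy alcohol F6, the 6-epimer of 21, and tosylation with retention (TsCl, DMAP, pyridine) rejoins the route at 22.

**Further compounds**

F1 | step 20 | alkenyl pinacolboronate of 22 (Bpin on C11, C11=C13H2) | C=C(B1OC(C)(C)C(C)(C)O1)[C@@H]([C@@H](OS(=O)(=O)c1ccc(C)cc1)[C@H]1O[C@]1(C)CO[Si](CC)(CC)CC)[C@H](O[Si](CC)(CC)CC)[C@@H](O[Si](C)(C)C(C)(C)C)C(=C)C(=O)OC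
F2 | step 23 | diene C8 alcohol (28 without the TES group) | C=C[C@H]1O[C@H]1[C@@]2(C)O[C@@H]2[C@H]3OC(=O)C(=C)[C@@H]3[C@H](O)[C@@H](O[Si](C)(C)C(C)(C)C)C(=C)C(=O)OC
F3 | step 23 | diene C8 epoxyangelate, 9-OTBS | C=C[C@H]1O[C@H]1[C@@]2(C)O[C@@H]2[C@H]3OC(=O)C(=C)[C@@H]3[C@H](OC(=O)[C@@]4(C)O[C@H]4C)[C@@H](O[Si](C)(C)C(C)(C)C)C(=C)C(=O)OC
F4 | step 23 | diene C9 allylic alcohol, 8-epoxyangelate | C=C[C@H]1O[C@H]1[C@@]2(C)O[C@@H]2[C@H]3OC(=O)C(=C)[C@@H]3[C@H](OC(=O)[C@@]4(C)O[C@H]4C)[C@@H](O)C(=C)C(=O)OC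
F5 | step 19 | C6 epoxy ketone from 21 | C#C[C@@H](C(=O)[C@H]1O[C@]1(C)CO[Si](CC)(CC)CC)[C@H](O[Si](CC)(CC)CC)[C@@H](O[Si](C)(C)C(C)(C)C)C(=C)C(=O)OC
F6 | step 19 | 6-epi alcohol (6-epimer of 21) | C#C[C@@H]([C@@H](O)[C@H]1O[C@]1(C)CO[Si](CC)(CC)CC)[C@H](O[Si](CC)(CC)CC)[C@@H](O[Si](C)(C)C(C)(C)C)C(=C)C(=O)OC
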